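**Plan**

- Locants: in each cyclopentane C1' = C(aryl)(CH3), C2' = C(CH3)2, then C3', C4', C5' (CH2 groups) back to C1'. Every operation is run on both halves at once.
- Retrosynthetic cuts, in order: four O–CH3; C3'H2 back to C3'=O; four C2'–CH3 bonds; C4'–C5' together with C3'–C4' (C4' excised as a one-carbon unit); the two [2+2] bonds of each cyclobutanone; two aryl–C1' bonds; last the central CH2–CH2 bond.
- Enabling feature: C1' bears aryl and CH3 and lies between two ring carbons. With C3' as a carbonyl, C2' without its methyls and C4' removed, each ring collapses to a 3-aryl-3-methylcyclobutanone. This ketone has a mirror plane through C1', C3', the CH3 carbon and the aryl ipso carbon, so C2' and C5' are enantiotopic CH2 groups, and C3'–C5' is a temporary ring bond to be traded for C4'–C5'.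
- Forward order: bibenzyl core, two isopropenyl groups, two cyclobutanones, then both cyclopentanones by one double enantioselective ring expansion of the achiral bis(cyclobutanone) (24 of the 30 skeletal carbons). After that come the enone, gem-dimethylation at C2', saturation, removal of C3'=O and O-demethylation.
- Stereochemistry: both quaternary centres (S,S) arise in the ring expansion from the catalyst-controlled choice of the migrating methylene. No later step can epimerise them.

Key step: step 6

Assumption: the sense of induction of the chiral scandium catalyst in step 6 cannot be taken from precedent. The ligand antipode that leads to the (S) centres is to be fixed in a trial on a half-size model ketone, and the route is drawn for that antipode.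

Remark: every step converts both identical halves. Species in which only one half has reacted are not listed.

**Route**

Step 1
Reactants: 1 3-bromo-4,5-dimethoxybenzaldehyde (two molecules)
Product: 2 (E)-1,2-bis(3-bromo-4,5-dimethoxyphenyl)ethene
Conditions: TiCl4, Zn dust, THF, 0 °C to reflux
Reagents that add atoms: none
Why: McMurry coupling, in which low-valent titanium joins two aldehyde carbons through a titanium pinacolate and deoxygenates it to the stilbene while aryl bromides and aryl methyl ethers are tolerated; the alkene geometry is of no consequence because step 2 saturates it.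

Step 2
Reactants: 2 (E)-1,2-bis(3-bromo-4,5-dimethoxyphenyl)ethene
Product: 3 1,2-bis(3-bromo-4,5-dimethoxyphenyl)ethane
Conditions: p-TsNHNH2 (excess), NaOAc, DME/H2O, reflux
Reagents that add atoms: none
Why: Diimide reduction, in which HN=NH released from the sulfonyl hydrazide transfers two hydrogens to the C=C bond in a concerted way and, unlike hydrogenation over palladium, should leave both C–Br bonds intact.

Step 3
Reactants: 3 1,2-bis(3-bromo-4,5-dimethoxyphenyl)ethane; 4 isopropenylboronic acid pinacol ester (2.5 equiv)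
Product: 5 1,2-bis[3,4-dimethoxy-5-(prop-1-en-2-yl)phenyl]ethane
Conditions: Pd(dppf)Cl2 (5 mol %), K2CO3, 1,4-dioxane/H2O, 90 °C
Reagents that add atoms: none
Why: Twofold Suzuki–Miyaura coupling of an aryl bromide with an alkenylboronate, a reaction that routinely tolerates one ortho methoxy group.

Step 4
Reactants: 5 1,2-bis[3,4-dimethoxy-5-(prop-1-en-2-yl)phenyl]ethane
Product: 6 1,2-bis[3-(2,2-dichloro-1-methyl-3-oxocyclobutyl)-4,5-dimethoxyphenyl]ethane (mixture of rac and meso forms)
Conditions: Cl3CCOCl, Zn–Cu couple, POCl3, Et2O, reflux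
Reagents that add atoms: trichloroacetyl chloride, ClC(=O)C(Cl)(Cl)Cl (enters as dichloroketene, ClC(Cl)=C=O)
Why: Ketene–alkene [2+2] cycloaddition in which the nucleophilic =CH2 terminus bonds to the ketene carbonyl carbon, so that CCl2 ends next to the benzylic carbon; the two stereocentres formed here vanish in step 5.

Step 5
Reactants: 6 1,2-bis[3-(2,2-dichloro-1-methyl-3-oxocyclobutyl)-4,5-dimethoxyphenyl]ethane
Product: 7 1,2-bis[3,4-dimethoxy-5-(1-methyl-3-oxocyclobutyl)phenyl]ethane (achiral)
Conditions: Zn dust, AcOH, rt to 50 °C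
Reagents that add atoms: none
Why: Reductive dechlorination of alpha-chloro ketones through zinc enolates, standard for dichloroketene adducts, which restores a mirror plane in each four-membered ring.

Step 6
Reactants: 7 1,2-bis[3,4-dimethoxy-5-(1-methyl-3-oxocyclobutyl)phenyl]ethane
Product: 10 1,2-bis{3,4-dimethoxy-5-[(1S)-1-methyl-3-oxocyclopentyl]phenyl}ethane, via bis(oxido-diazonium) adduct 8 (not isolated), via bis(alpha-silyl ketone) 9 (not isolated)
Conditions: Me3SiCHN2 (2.5 equiv, hexanes), Sc(OTf)3 (20 mol %), C2-symmetric N,N'-dioxide ligand made from pipecolic acid 2,6-diisopropylanilide with a propane-1,3-diyl linker (22 mol %, using the enantiomer that gives 10), 4 Å MS, toluene, −20 °C; then 1 M HCl, THF, rt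
Reagents that add atoms: (trimethylsilyl)diazomethane, C[Si](C)(C)C=[N+]=[N-]
Why: Proposed new method: the chiral Sc(OTf)3–N,N'-dioxide complex binds each strained carbonyl of 7, the nucleophilic carbon of Me3SiCHN2 (the future C4') adds to C3' to give adduct 8, and the ring methylene that stands antiperiplanar to the C4'–N2 bond migrates from C3' to C4' with loss of N2, which makes the C4'–C5' bond and gives 9, whose silyl groups are taken off by acid. Each cyclopentane ring is therefore closed by a four-to-five ring expansion (1,2-alkyl shift of the Tiffeneau–Demjanov type) in which the temporary C3'–C5' bond is traded for C4'–C5', and the loss of cyclobutanone strain makes 10 much less electrophilic than 7, so that a second insertion should not compete. The closest known reaction types are the Sc(OTf)3-catalysed homologation of arylcyclobutanones with Me3SiCHN2 in racemic form, the desymmetrising ring expansion of 4-substituted cyclohexanones with diazoacetates under chiral aluminium Lewis acids and the asymmetric Baeyer–Villiger desymmetrisation of 3-substituted cyclobutanones, whereas a catalytic choice between the enantiotopic methylenes of a 3,3-disubstituted cyclobutanone by a diazo carbon nucleophile has not been shown. C1' becomes stereogenic only through that choice: the catalyst sets the configuration of the transient centre C4' (H, SiMe3, N2), the rotamer with SiMe3 anti to the scandium-bound oxygen then places only one of the two methylenes anti to N2, and the information is thus relayed to C1' before C4' loses its stereogenicity on protodesilylation. The step needs enantiotopic-group selectivity together with a defined face of attack at C3'; regioselectivity is no issue because the two alpha carbons are mirror-related CH2 groups, and the bulky 2,3-dimethoxyaryl group on C1' is expected to direct the nucleophile to the opposite ring face, as in additions to 3-substituted cyclobutanones. As two independent events occur in one molecule, most of the minor sense of induction should end in the meso (R,S) diastereomer, so that the (S,S) compound should gain in enantiomeric purity once the meso compound is removed by crystallisation or by chromatography on a chiral phase.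

Step 7
Reactants: 10 1,2-bis{3,4-dimethoxy-5-[(1S)-1-methyl-3-oxocyclopentyl]phenyl}ethane
Product: 12 1,2-bis{3,4-dimethoxy-5-[(1R)-1-methyl-4-oxocyclopent-2-en-1-yl]phenyl}ethane, via bis(silyl enol ether) 11 (not isolated)
Conditions: LiN(i-Pr)2, Me3SiCl, THF, −78 °C; crude 11, then Pd(OAc)2 (2.2 equiv), MeCN, rt
Reagents that add atoms: chlorotrimethylsilane, C[Si](C)(C)Cl (silyl groups of 11 only; none of its atoms stay in 12)
Why: Saegusa–Ito oxidation, in which kinetic enolisation takes place at the unhindered C4' and only this enol ether can lose a beta hydrogen (C5'–H) from its palladium enolate, because on the other side C1' is quaternary (same spatial arrangement at C1', descriptor changes to R by the priority rules).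

Step 8
Reactants: 12 1,2-bis{3,4-dimethoxy-5-[(1R)-1-methyl-4-oxocyclopent-2-en-1-yl]phenyl}ethane
Product: 13 1,2-bis{3,4-dimethoxy-5-[(1R)-1,5,5-trimethyl-4-oxocyclopent-2-en-1-yl]phenyl}ethane
Conditions: KOt-Bu (6 equiv), MeI (excess), THF/t-BuOH, 0 °C to rt
Reagents that add atoms: iodomethane, CI
Why: Exhaustive enolate alkylation, in which C2' is the only enolisable position of a 4,4-disubstituted cyclopent-2-enone (the gamma carbon C1' is quaternary), so that the cross-conjugated dienolate is methylated twice there, a sequence well known for 4-aryl-4-methylcyclopentenones.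

Step 9
Reactants: 13 1,2-bis{3,4-dimethoxy-5-[(1R)-1,5,5-trimethyl-4-oxocyclopent-2-en-1-yl]phenyl}ethane
Product: 14 1,2-bis{3,4-dimethoxy-5-[(1R)-1,2,2-trimethyl-3-oxocyclopentyl]phenyl}ethane
Conditions: H2 (1 atm), Pd/C, EtOAc, rt
Reagents that add atoms: none
Why: Heterogeneous catalytic hydrogenation of a disubstituted enone C=C bond, which creates no stereocentre and leaves ketone, arenes and ethers untouched.

Step 10
Reactants: 14 1,2-bis{3,4-dimethoxy-5-[(1R)-1,2,2-trimethyl-3-oxocyclopentyl]phenyl}ethane
Product: 16 1,2-bis{3,4-dimethoxy-5-[(1S)-1,2,2-trimethylcyclopentyl]phenyl}ethane, via bis(hydrazone) 15 (not isolated)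
Conditions: N2H4·H2O, KOH, diethylene glycol, 130 °C, then 200 °C with removal of water
Reagents that add atoms: hydrazine, NN (nitrogen atoms of 15 only; none stay in 16)
Why: Wolff–Kishner reduction in the Huang-Minlon procedure, precedented for 3-aryl-2,2,3-trimethylcyclopentanones, which touches no stereocentre (descriptor returns to S by the priority rules) and in which any partial ether cleavage is harmless because step 11 removes all methyl ethers.

Step 11
Reactants: 16 1,2-bis{3,4-dimethoxy-5-[(1S)-1,2,2-trimethylcyclopentyl]phenyl}ethane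
Product: 18 5,5'-(ethane-1,2-diyl)bis{3-[(1S)-1,2,2-trimethylcyclopentyl]benzene-1,2-diol}, via bis(bromobenzodioxaborole) 17 (not isolated)
Conditions: BBr3 (6 equiv), CH2Cl2, −78 °C to rt; then degassed H2O, under argon
Reagents that add atoms: boron tribromide, BrB(Br)Br (boron and bromine of 17 only; none stay in 18)
Why: Lewis acid cleavage of aryl methyl ethers with BBr3, the standard release of hindered catechols, with work-up under inert gas because the product is sensitive to air oxidation.

**Compound list**

| No. | Name | SMILES | Role |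
|---|---|---|---|
| 1 | 3-bromo-4,5-dimethoxybenzaldehyde | COc1cc(C=O)cc(Br)c1OC | starting material |
| 2 | (E)-1,2-bis(3-bromo-4,5-dimethoxyphenyl)ethene | COc1cc(/C=C/c2cc(Br)c(OC)c(OC)c2)cc(Br)c1OC | intermediate |
| 3 | 1,2-bis(3-bromo-4,5-dimethoxyphenyl)ethane | COc1cc(CCc2cc(Br)c(OC)c(OC)c2)cc(Br)c1OC | intermediate |
| 4 | isopropenylboronic acid pinacol ester | CC(=C)B1OC(C)(C)C(C)(C)O1 | starting material |
| 5 | 1,2-bis[3,4-dimethoxy-5-(prop-1-en-2-yl)phenyl]ethane | COc1cc(CCc2cc(C(C)=C)c(OC)c(OC)c2)cc(C(C)=C)c1OC | intermediate |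
| 6 | 1,2-bis[3-(2,2-dichloro-1-methyl-3-oxocyclobutyl)-4,5-dimethoxyphenyl]ethane, rac/meso mixture | COc1cc(CCc2cc(C3(C)CC(=O)C3(Cl)Cl)c(OC)c(OC)c2)cc(C2(C)CC(=O)C2(Cl)Cl)c1OC | intermediate |
| 7 | 1,2-bis[3,4-dimethoxy-5-(1-methyl-3-oxocyclobutyl)phenyl]ethane, achiral | COc1cc(CCc2cc(C3(C)CC(=O)C3)c(OC)c(OC)c2)cc(C2(C)CC(=O)C2)c1OC | intermediate |
| 8 | bis(oxido-diazonium) adduct of 7 with Me3SiCHN2, drawn metal-free; working model: oxygen cis to aryl, silyl-bearing carbon S | C[Si](C)(C)[C@H]([N+]#N)[C@]4([O-])C[C@](C)(C4)c1cc(CCc2cc(OC)c(OC)c([C@]3(C)C[C@@]([O-])([C@@H]([N+]#N)[Si](C)(C)C)C3)c2)cc(OC)c1OC | intermediate (not isolated) |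
| 9 | 1,2-bis{3,4-dimethoxy-5-[(1R)-1-methyl-3-oxo-4-(trimethylsilyl)cyclopentyl]phenyl}ethane, configuration at C4' of no consequence | C4C(=O)C([Si](C)(C)C)C[C@]4(C)c1cc(CCc2cc(OC)c(OC)c([C@@]3(C)CC([Si](C)(C)C)C(=O)C3)c2)cc(OC)c1OC | intermediate (not isolated) |
| 10 | 1,2-bis{3,4-dimethoxy-5-[(1S)-1-methyl-3-oxocyclopentyl]phenyl}ethane | C4C(=O)CC[C@]4(C)c1cc(CCc2cc(OC)c(OC)c([C@@]3(C)CCC(=O)C3)c2)cc(OC)c1OC | intermediate |
| 11 | 1,2-bis{3,4-dimethoxy-5-[(1S)-1-methyl-3-(trimethylsilyloxy)cyclopent-3-en-1-yl]phenyl}ethane | C4C(O[Si](C)(C)C)=CC[C@]4(C)c1cc(CCc2cc(OC)c(OC)c([C@@]3(C)CC=C(O[Si](C)(C)C)C3)c2)cc(OC)c1OC | intermediate (not isolated) |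
| 12 | 1,2-bis{3,4-dimethoxy-5-[(1R)-1-methyl-4-oxocyclopent-2-en-1-yl]phenyl}ethane | C4C(=O)C=C[C@]4(C)c1cc(CCc2cc(OC)c(OC)c([C@@]3(C)C=CC(=O)C3)c2)cc(OC)c1OC | intermediate |
| 13 | 1,2-bis{3,4-dimethoxy-5-[(1R)-1,5,5-trimethyl-4-oxocyclopent-2-en-1-yl]phenyl}ethane | CC4(C)C(=O)C=C[C@]4(C)c1cc(CCc2cc(OC)c(OC)c([C@@]3(C)C=CC(=O)C3(C)C)c2)cc(OC)c1OC | intermediate |
| 14 | 1,2-bis{3,4-dimethoxy-5-[(1R)-1,2,2-trimethyl-3-oxocyclopentyl]phenyl}ethane | CC4(C)C(=O)CC[C@]4(C)c1cc(CCc2cc(OC)c(OC)c([C@@]3(C)CCC(=O)C3(C)C)c2)cc(OC)c1OC | intermediate |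
| 15 | 1,2-bis{5-[(1S)-3-hydrazinylidene-1,2,2-trimethylcyclopentyl]-3,4-dimethoxyphenyl}ethane | CC4(C)C(=NN)CC[C@]4(C)c1cc(CCc2cc(OC)c(OC)c([C@@]3(C)CCC(=NN)C3(C)C)c2)cc(OC)c1OC | intermediate (not isolated) |
| 16 | 1,2-bis{3,4-dimethoxy-5-[(1S)-1,2,2-trimethylcyclopentyl]phenyl}ethane | CC4(C)CCC[C@]4(C)c1cc(CCc2cc(OC)c(OC)c([C@@]3(C)CCCC3(C)C)c2)cc(OC)c1OC | intermediate |
| 17 | 1,2-bis{2-bromo-7-[(1S)-1,2,2-trimethylcyclopentyl]-1,3,2-benzodioxaborol-5-yl}ethane | CC4(C)CCC[C@]4(C)c1cc(CCc2cc5OB(Br)Oc5c([C@@]3(C)CCCC3(C)C)c2)cc2OB(Br)Oc12 | intermediate (not isolated) |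
| 18 | 5,5'-(ethane-1,2-diyl)bis{3-[(1S)-1,2,2-trimethylcyclopentyl]benzene-1,2-diol} | CC1(C)CCC[C@]1(C)c1cc(CCc2cc(O)c(O)c([C@@]3(C)CCCC3(C)C)c2)cc(O)c1O | target |

Total step count: 11
Longest linear sequence: 11 steps (1 to 18)

**Steps most likely to fail**

1. Step 6 (Proposed new method).
   - Risk: the discrimination between the two enantiotopic methylenes may be too weak. Control of the carbonyl face, control of the diazo carbon face and the rotamer preference must all act in the same sense. Removal of the meso diastereomer may also be laborious, because its stereocentres are remote from each other.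
   - Fallback by known chemistry, from 7 back to the route at 12: enantioselective deprotonation of both cyclobutanones with the appropriate enantiomer of C2-symmetric lithium bis(1-phenylethyl)amide in the presence of Me3SiCl (THF, −100 °C) should give the bis(cyclobutenyl silyl ether) F1. Simmons–Smith cyclopropanation (Et2Zn, CH2I2, CH2Cl2) should give the bis(siloxybicyclo[2.1.0]pentane) F2, in which the C4'–C5' bond is already in place. FeCl3 in DMF at 0 °C should cleave the central ring bond to the bis(beta-chloro ketone) F3, and NaOAc in MeOH at reflux should eliminate HCl to give 12.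

2. Step 4.
   - Risk: zinc salts may trigger cationic oligomerisation of the electron-rich isopropenylarene, and the second cycloaddition at the twisted, ortho-substituted styrene may be sluggish.
   - Fallback from 5 back to the route at 7 (step 5 is then not needed): a keteniminium [2+2] cycloaddition with the salt made from N,N-dimethylacetamide, Tf2O and 2,4,6-collidine (1,2-dichloroethane, reflux) should give the bis(cyclobutaniminium triflate) F4. Hydrolysis of F4 with aqueous NaHCO3 should deliver 7 without any chlorine to remove.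

3. Step 10.
   - Risk: hydrazone formation at the neopentyl-type carbonyl next to C2' may be slow, so that one or both carbonyl groups survive, and some methyl ethers may be lost in hot alkali.
   - Fallback from 14 back to the route at 16: radical deoxygenation. LiAlH4 (THF, 0 °C) should give the bis(cyclopentanol) F5 as a mixture of carbinol epimers. NaH, CS2 and then MeI should give the bis(S-methyl xanthate) F6, and Barton–McCombie reduction (Bu3SnH, AIBN, toluene, reflux) should give 16.

**Further compounds**

F1 | step 6 | 1,2-bis{3,4-dimethoxy-5-[(1R)-1-methyl-3-(trimethylsilyloxy)cyclobut-2-en-1-yl]phenyl}ethane | C4C(O[Si](C)(C)C)=C[C@]4(C)c1cc(CCc2cc(OC)c(OC)c([C@@]3(C)C=C(O[Si](C)(C)C)C3)c2)cc(OC)c1OC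
F2 | step 6 | 1,2-bis{3,4-dimethoxy-5-[(2R)-2-methyl-4-(trimethylsilyloxy)bicyclo[2.1.0]pentan-2-yl]phenyl}ethane, face of cyclopropanation of no consequence | C4C5(O[Si](C)(C)C)CC5[C@]4(C)c1cc(CCc2cc(OC)c(OC)c([C@@]3(C)C6CC6(O[Si](C)(C)C)C3)c2)cc(OC)c1OC
F3 | step 6 | 1,2-bis{3-[(1S)-2-chloro-1-methyl-4-oxocyclopentyl]-4,5-dimethoxyphenyl}ethane, configuration at the C–Cl carbon of no consequence | C4C(=O)CC(Cl)[C@]4(C)c1cc(CCc2cc(OC)c(OC)c([C@@]3(C)C(Cl)CC(=O)C3)c2)cc(OC)c1OC
F4 | step 4 | bis(N,N-dimethylcyclobutaniminium) bis(triflate) corresponding to 7 | C[N+](C)=C4CC(C)(C4)c1cc(CCc2cc(OC)c(OC)c(C3(C)CC(=[N+](C)C)C3)c2)cc(OC)c1OC.[O-]S(=O)(=O)C(F)(F)F.[O-]S(=O)(=O)C(F)(F)F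
F5 | step 10 | 1,2-bis{5-[(1S)-3-hydroxy-1,2,2-trimethylcyclopentyl]-3,4-dimethoxyphenyl}ethane, carbinol epimers | CC4(C)C(O)CC[C@]4(C)c1cc(CCc2cc(OC)c(OC)c([C@@]3(C)CCC(O)C3(C)C)c2)cc(OC)c1OC
F6 | step 10 | bis(O-cyclopentyl S-methyl dithiocarbonate) of F5 | CC4(C)C(OC(=S)SC)CC[C@]4(C)c1cc(CCc2cc(OC)c(OC)c([C@@]3(C)CCC(OC(=S)SC)C3(C)C)c2)cc(OC)c1OC
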